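Ring B is built, not bought. The strategic disconnection is its C1–C6 bond: C1–C4 and their oxygens trace back to dimethyl squarate, C5 and C6 to an alkenyl group bonded through its substituted carbon. The precursor is a squarate-derived cyclobutenone whose sp3 carbon bears that alkenyl group and a silyloxy group. Thermolysis unzips it to a dienylketene, and 6π electrocyclisation then closes ring B, fixing all six positions at once: free hydroxyl at C1 (the handle for the enone arm), methoxy at C2 and C3, silyloxy at C4, the quaternary 1,1-dimethylallyl group at C5, hydrogen at C6. The feature exploited is ring B's contiguous C2–C3–C4 oxygenation beside the C5 quaternary substituent.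

Key step: step 4

Remark: the alkenyl unit has to be a vinyl group substituted at its point of attachment (a 1-substituted vinyl), because only then does the side chain land on C5 and hydrogen on C6; compounds 2 and 5 are taken as commercial, and the 4'-hydroxyl travels as a triisopropylsilyl ether because a free phenoxide would add to the vinyl ketone.

Step 1
Reactants: 1 1-chloro-3-methylbut-2-ene (prenyl chloride); 2 N-methoxy-N-methylacetamide
Product: 4 3,3-dimethylpent-4-en-2-one, via prenylmagnesium chloride 3 (not isolated)
Conditions: Mg, THF, 0 °C; then 2, THF, −78 → 0 °C; aq. HCl (1 M); distillation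
Reagents that add atoms: none
Why: Weinreb ketone synthesis with an allylic Grignard reagent, in which the prenyl reagent should bond through its dimethyl-substituted γ-carbon (allylic transposition through a cyclic transition state) and the N-methoxy-N-methyl amide releases the ketone only on acidic work-up, which rules out a second addition.

Step 2
Reactants: 4 3,3-dimethylpent-4-en-2-one; 5 2,4,6-triisopropylbenzenesulfonohydrazide
Product: 6 (E)-N'-(3,3-dimethylpent-4-en-2-ylidene)-2,4,6-triisopropylbenzenesulfonohydrazide (trisylhydrazone; sulfonamide nitrogen anti to the quaternary carbon)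
Conditions: MeOH, conc. HCl (cat.), rt; then −20 °C (crystallisation)
Reagents that add atoms: none
Why: Acid-catalysed hydrazone formation from a ketone and a sulfonyl hydrazide, well established for tert-alkyl methyl ketones, in which the sulfonamide nitrogen should settle anti to the quaternary carbon and thus syn to the methyl group that is deprotonated next.

Step 3
Reactants: 6 trisylhydrazone; 7 dimethyl squarate (3,4-dimethoxycyclobut-3-ene-1,2-dione)
Product: 10 racemic 4-(tert-butyldimethylsilyloxy)-2,3-dimethoxy-4-(3,3-dimethylpenta-1,4-dien-2-yl)cyclobut-2-en-1-one, via 3,3-dimethylpenta-1,4-dien-2-yllithium 8 (not isolated), via lithium cyclobutenolate 9 (not isolated)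
Conditions: n-BuLi (2.05 equiv), THF, −78 °C, then 0 °C (N2 evolution); cannulate into 7, THF, −78 °C; TBSOTf (1.5 equiv), −78 → −20 °C; aq. NaHCO3
Reagents that add atoms: tert-butyldimethylsilyl trifluoromethanesulfonate (TBSOTf), CC(C)(C)[Si](C)(C)OS(=O)(=O)C(F)(F)F
Why: Shapiro reaction followed by 1,2-addition and O-silylation, in which double deprotonation of the trisylhydrazone (the methyl group holds the only α-hydrogens) and loss of sulfinate and N2 should give vinyllithium 8, which adds once to a squarate carbonyl at −78 °C as alkenyllithiums normally do, after which alkoxide 9 is trapped by the silyl triflate; the new carbinol centre forms as a racemate (no chiral influence) and is erased in step 4.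

Step 4
Reactants: 10 racemic 4-(tert-butyldimethylsilyloxy)-2,3-dimethoxy-4-(3,3-dimethylpenta-1,4-dien-2-yl)cyclobut-2-en-1-one
Product: 13 4-(tert-butyldimethylsilyloxy)-2,3-dimethoxy-5-(2-methylbut-3-en-2-yl)phenol, via (Z)-dienylketene 11 (not isolated), via cyclohexa-2,4-dienone 12 (not isolated)
Conditions: p-xylene (0.02 M, degassed), 140 °C, Ar
Reagents that add atoms: none
Why: Moore rearrangement, in which thermal conrotatory 4π opening of the cyclobutenone cleaves the bond between the carbonyl carbon and the silyloxy-bearing sp3 carbon and should give (Z)-dienylketene 11. Disrotatory 6π electrocyclisation then joins the ketene carbon to the terminal methylene (the C1–C6 bond of ring B), closing the six-membered carbocycle as dienone 12, which enolises to phenol 13. The closest known reaction type is the thermal ring expansion of squarate-derived 4-alkenyl-4-oxycyclobutenones to hydroquinone derivatives, here applied to an alkenyl group whose attachment carbon carries a quaternary substituent. No stereocentre is created and the racemic carbinol centre of 10 disappears. The step needs torquoselectivity, which the silyloxy donor secures by rotating outward so that the alkenyl group turns inward and lies next to the ketene. It also needs ring closure to outpace capture of the ketene by the remote vinyl group, which is expected because the diene terminus is held within bonding distance whereas the neopentyl-type vinyl group could only give a strained bicyclic cyclobutanone.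

Step 5
Reactants: 14 4-hydroxyacetophenone
Product: 15 1-[4-(triisopropylsilyloxy)phenyl]ethan-1-one
Conditions: i-Pr3SiCl, imidazole, DMF, rt
Reagents that add atoms: chlorotriisopropylsilane (TIPSCl), CC(C)[Si](Cl)(C(C)C)C(C)C
Why: Imidazole-promoted silylation of a phenol, chosen so that no phenoxide can add to the vinyl ketone in steps 6 and 8 and so that this group leaves together with the ring B silyl ether in step 9.

Step 6
Reactants: 15 1-[4-(triisopropylsilyloxy)phenyl]ethan-1-one
Product: 16 1-[4-(triisopropylsilyloxy)phenyl]prop-2-en-1-one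
Conditions: (CH2O)n, i-Pr2NH2+ CF3CO2− (1 equiv), CF3CO2H (10 mol %), THF, reflux; store cold over BHT and use at once
Reagents that add atoms: formaldehyde (used as paraformaldehyde), C=O
Why: Mannich condensation–elimination (α-methylenation) of an aryl methyl ketone with formaldehyde under secondary-ammonium promotion, a known one-flask route to aryl vinyl ketones, helped here by the acetyl group being the only enolisable site and by the tolerance of the aryl silyl ether for the weakly acidic medium.

Step 7
Reactants: 13 4-(tert-butyldimethylsilyloxy)-2,3-dimethoxy-5-(2-methylbut-3-en-2-yl)phenol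
Product: 17 4-(tert-butyldimethylsilyloxy)-2,3-dimethoxy-5-(2-methylbut-3-en-2-yl)phenyl trifluoromethanesulfonate
Conditions: Tf2O, pyridine, CH2Cl2, −20 → 0 °C
Reagents that add atoms: trifluoromethanesulfonic anhydride (Tf2O), O=S(=O)(OS(=O)(=O)C(F)(F)F)C(F)(F)F
Why: O-Sulfonylation of a phenol with triflic anhydride and pyridine, unambiguous because C1 carries the only free hydroxyl and the hindered aryl silyl ether is inert to these conditions.

Step 8
Reactants: 17 aryl triflate; 16 1-[4-(triisopropylsilyloxy)phenyl]prop-2-en-1-one
Product: 18 (E)-3-[4-(tert-butyldimethylsilyloxy)-2,3-dimethoxy-5-(2-methylbut-3-en-2-yl)phenyl]-1-[4-(triisopropylsilyloxy)phenyl]prop-2-en-1-one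
Conditions: Pd(OAc)2 (5 mol %), 1,3-bis(diphenylphosphino)propane (6 mol %), Et3N (2 equiv), BHT (cat.), DMF, 80 °C
Reagents that add atoms: none
Why: Mizoroki–Heck reaction, in which the aryl triflate adds oxidatively to zerovalent palladium formed in the flask, the arylpalladium species inserts the electron-poor terminal alkene with aryl transfer to its CH2 carbon, and syn β-hydride elimination should give the E enone, while the hindered, unactivated vinyl group of the dimethylallyl unit is not expected to compete.

Step 9
Reactants: 18 bis-silylated chalcone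
Product: 19 (E)-3-[4-hydroxy-2,3-dimethoxy-5-(2-methylbut-3-en-2-yl)phenyl]-1-(4-hydroxyphenyl)prop-2-en-1-one
Conditions: n-Bu4NF (2.5 equiv), AcOH (2.5 equiv), THF, 0 °C → rt
Reagents that add atoms: none
Why: Fluoride-induced cleavage of both aryl silyl ethers, driven by Si–F bond formation and buffered with acetic acid so that the phenols are released without exposing the enone to basic phenoxide.

Step 10
Reactants: 19 (E)-3-[4-hydroxy-2,3-dimethoxy-5-(2-methylbut-3-en-2-yl)phenyl]-1-(4-hydroxyphenyl)prop-2-en-1-one
Product: 20 (E)-3-[3,4-dihydroxy-2-methoxy-5-(2-methylbut-3-en-2-yl)phenyl]-1-(4-hydroxyphenyl)prop-2-en-1-one (target)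
Conditions: BCl3 (1 M in CH2Cl2, 4 equiv), CH2Cl2, −78 → 0 °C; then H2O, 0 °C
Reagents that add atoms: none
Why: Hydroxyl-directed Lewis-acid cleavage of an aryl methyl ether, in which the C4 oxygen binds boron and holds it against the C3 methoxy oxygen (also the central, most crowded oxygen of the C2–C3–C4 array) so that chloride should remove that methyl group, whereas the C2 methoxy group has no neighbouring hydroxyl or carbonyl to chelate boron and should survive at low temperature.

Compound list
1 | 1-chloro-3-methylbut-2-ene (prenyl chloride) | CC(C)=CCCl | starting material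
2 | N-methoxy-N-methylacetamide | CC(=O)N(C)OC | starting material
3 | prenylmagnesium chloride (3-methylbut-2-en-1-ylmagnesium chloride) | CC(C)=CC[Mg]Cl | intermediate (not isolated)
4 | 3,3-dimethylpent-4-en-2-one | CC(=O)C(C)(C)C=C | intermediate
5 | 2,4,6-triisopropylbenzenesulfonohydrazide | CC(C)c1cc(C(C)C)c(S(=O)(=O)NN)c(C(C)C)c1 | starting material
6 | (E)-N'-(3,3-dimethylpent-4-en-2-ylidene)-2,4,6-triisopropylbenzenesulfonohydrazide | C/C(=N\NS(=O)(=O)c1c(C(C)C)cc(C(C)C)cc1C(C)C)C(C)(C)C=C | intermediate
7 | dimethyl squarate (3,4-dimethoxycyclobut-3-ene-1,2-dione) | COC1=C(OC)C(=O)C1=O | starting material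
8 | 3,3-dimethylpenta-1,4-dien-2-yllithium | [Li]C(=C)C(C)(C)C=C | intermediate (not isolated)
9 | lithium 2,3-dimethoxy-1-(3,3-dimethylpenta-1,4-dien-2-yl)-4-oxocyclobut-2-en-1-olate (racemic) | COC1=C(OC)C([O-])(C(=C)C(C)(C)C=C)C1=O.[Li+] | intermediate (not isolated)
10 | racemic 4-(tert-butyldimethylsilyloxy)-2,3-dimethoxy-4-(3,3-dimethylpenta-1,4-dien-2-yl)cyclobut-2-en-1-one | COC1=C(OC)C(O[Si](C)(C)C(C)(C)C)(C(=C)C(C)(C)C=C)C1=O | intermediate
11 | (3Z)-4-(tert-butyldimethylsilyloxy)-2,3-dimethoxy-6,6-dimethyl-5-methylideneocta-1,3,7-trien-1-one (dienylketene) | O=C=C(OC)/C(OC)=C(/O[Si](C)(C)C(C)(C)C)C(=C)C(C)(C)C=C | intermediate (not isolated)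
12 | 4-(tert-butyldimethylsilyloxy)-2,3-dimethoxy-5-(2-methylbut-3-en-2-yl)cyclohexa-2,4-dien-1-one | COC1=C(OC)C(O[Si](C)(C)C(C)(C)C)=C(C(C)(C)C=C)CC1=O | intermediate (not isolated)
13 | 4-(tert-butyldimethylsilyloxy)-2,3-dimethoxy-5-(2-methylbut-3-en-2-yl)phenol | COc1c(O)cc(C(C)(C)C=C)c(O[Si](C)(C)C(C)(C)C)c1OC | intermediate
14 | 4-hydroxyacetophenone | CC(=O)c1ccc(O)cc1 | starting material
15 | 1-[4-(triisopropylsilyloxy)phenyl]ethan-1-one | CC(=O)c1ccc(O[Si](C(C)C)(C(C)C)C(C)C)cc1 | intermediate
16 | 1-[4-(triisopropylsilyloxy)phenyl]prop-2-en-1-one | C=CC(=O)c1ccc(O[Si](C(C)C)(C(C)C)C(C)C)cc1 | intermediate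
17 | 4-(tert-butyldimethylsilyloxy)-2,3-dimethoxy-5-(2-methylbut-3-en-2-yl)phenyl trifluoromethanesulfonate | COc1c(OS(=O)(=O)C(F)(F)F)cc(C(C)(C)C=C)c(O[Si](C)(C)C(C)(C)C)c1OC | intermediate
18 | (E)-3-[4-(tert-butyldimethylsilyloxy)-2,3-dimethoxy-5-(2-methylbut-3-en-2-yl)phenyl]-1-[4-(triisopropylsilyloxy)phenyl]prop-2-en-1-one | C=CC(C)(C)c1cc(/C=C/C(=O)c2ccc(O[Si](C(C)C)(C(C)C)C(C)C)cc2)c(OC)c(OC)c1O[Si](C)(C)C(C)(C)C | intermediate
19 | (E)-3-[4-hydroxy-2,3-dimethoxy-5-(2-methylbut-3-en-2-yl)phenyl]-1-(4-hydroxyphenyl)prop-2-en-1-one | C=CC(C)(C)c1cc(/C=C/C(=O)c2ccc(O)cc2)c(OC)c(OC)c1O | intermediate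
20 | (E)-3-[3,4-dihydroxy-2-methoxy-5-(2-methylbut-3-en-2-yl)phenyl]-1-(4-hydroxyphenyl)prop-2-en-1-one (InflamNat IN0234) | C=CC(C)(C)c1cc(/C=C/C(=O)c2ccc(O)cc2)c(OC)c(O)c1O | target

Total step count: 10. Longest linear sequence: 8 steps (steps 1, 2, 3, 4, 7, 8, 9, 10); steps 5 and 6 form the short side branch.

Steps most likely to fail

1. Step 4 (key step). What may go wrong: the bulky alkenyl group may resist inward rotation, or the reactive conformer of the dienylketene may be disfavoured by crowding between the silyloxy group and the quaternary carbon. The ketene would then be lost to dimerisation, to acylation of the product phenol or to reaction at the remote vinyl group before it cyclises. The fallback sets out from lithium cyclobutenolate 9, generated as in step 3 and quenched with aqueous NH4Cl in place of the silyl triflate. This gives the free carbinol, racemic 4-hydroxy-2,3-dimethoxy-4-(3,3-dimethylpenta-1,4-dien-2-yl)cyclobut-2-en-1-one F1. Thermolysis of this smaller, unprotected variant (p-xylene, reflux, argon) is the classical form of the same ring expansion and should give 2,3-dimethoxy-5-(2-methylbut-3-en-2-yl)benzene-1,4-diol F2. Its two hydroxyls differ sharply in steric access, since the C1 hydroxyl has a hydrogen neighbour and the C4 hydroxyl sits between a methoxy group and the tertiary alkyl group. One equivalent of PhNTf2 with Et3N (CH2Cl2, 0 °C, air excluded) should therefore sulfonylate C1 and give 4-hydroxy-2,3-dimethoxy-5-(2-methylbut-3-en-2-yl)phenyl trifluoromethanesulfonate F3. Silylation of the remaining hindered hydroxyl (TBSOTf, 2,6-lutidine, CH2Cl2) rejoins the route at triflate 17.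

2. Step 8. What may go wrong: oxidative addition of the electron-rich, ortho-substituted triflate may be slow, so that polymerisation of the vinyl ketone or reduction of the triflate takes over. The fallback sets out from triflate 17 and builds the enone by carbonyl chemistry. Palladium-catalysed formylation (Pd(OAc)2, 1,3-bis(diphenylphosphino)propane, CO at 1 atm, Et3SiH, Et3N, DMF, 70 °C) should give 4-(tert-butyldimethylsilyloxy)-2,3-dimethoxy-5-(2-methylbut-3-en-2-yl)benzaldehyde F4. Addition of the lithium enolate generated from ketone 15 with LiN(SiMe3)2 (THF, −78 °C) should give the racemic aldol, 3-[4-(tert-butyldimethylsilyloxy)-2,3-dimethoxy-5-(2-methylbut-3-en-2-yl)phenyl]-3-hydroxy-1-[4-(triisopropylsilyloxy)phenyl]propan-1-one F5. Mesylation and elimination (MeSO2Cl, Et3N, CH2Cl2, 0 °C → rt) then deliver the E enone and rejoin the route at 18. Compound 16 is no longer needed in this variant.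

3. Step 10. What may go wrong: discrimination between the two methyl ethers may be incomplete, or the acid released may induce cyclisation of the C4 hydroxyl onto the neighbouring dimethylallyl alkene. The fallback sets out from diol 19 and replaces Lewis-acid cleavage by oxidative demethylation of the 2-methoxyphenol unit. IBX (DMF, 0 °C → rt) oxygenates the methoxy-bearing ortho position of the electron-rich C4 phenol; the other ortho position is blocked by the quaternary group and the 4'-phenol is deactivated by its para acyl group. Loss of methanol gives the ortho-quinone, 3-methoxy-4-[(E)-3-(4-hydroxyphenyl)-3-oxoprop-1-enyl]-6-(2-methylbut-3-en-2-yl)cyclohexa-3,5-diene-1,2-dione F6. Brief reduction in the same flask with aqueous Na2S2O4 at 0 °C returns the catechol and reaches target 20.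

Further compounds
F1 | step 4 | racemic 4-hydroxy-2,3-dimethoxy-4-(3,3-dimethylpenta-1,4-dien-2-yl)cyclobut-2-en-1-one | COC1=C(OC)C(O)(C(=C)C(C)(C)C=C)C1=O
F2 | step 4 | 2,3-dimethoxy-5-(2-methylbut-3-en-2-yl)benzene-1,4-diol | COc1c(O)cc(C(C)(C)C=C)c(O)c1OC
F3 | step 4 | 4-hydroxy-2,3-dimethoxy-5-(2-methylbut-3-en-2-yl)phenyl trifluoromethanesulfonate | COc1c(OS(=O)(=O)C(F)(F)F)cc(C(C)(C)C=C)c(O)c1OC
F4 | step 8 | 4-(tert-butyldimethylsilyloxy)-2,3-dimethoxy-5-(2-methylbut-3-en-2-yl)benzaldehyde | COc1c(C=O)cc(C(C)(C)C=C)c(O[Si](C)(C)C(C)(C)C)c1OC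
F5 | step 8 | racemic 3-[4-(tert-butyldimethylsilyloxy)-2,3-dimethoxy-5-(2-methylbut-3-en-2-yl)phenyl]-3-hydroxy-1-[4-(triisopropylsilyloxy)phenyl]propan-1-one | COc1c(C(O)CC(=O)c2ccc(O[Si](C(C)C)(C(C)C)C(C)C)cc2)cc(C(C)(C)C=C)c(O[Si](C)(C)C(C)(C)C)c1OC
F6 | step 10 | 3-methoxy-4-[(E)-3-(4-hydroxyphenyl)-3-oxoprop-1-enyl]-6-(2-methylbut-3-en-2-yl)cyclohexa-3,5-diene-1,2-dione | C=CC(C)(C)C1=CC(/C=C/C(=O)c2ccc(O)cc2)=C(OC)C(=O)C1=O
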